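Numbering: ring A is the fused guaiacol ring. Ring B is the 3,4-dihydronaphthalene carbocycle (C1H=C2, C3H, C4H2, C4a, C8a). Ring C is the aroyl guaiacol ring, C9 the CH2OH carbon and C7' the ketone carbon.
Enabling feature: the C1=C2–C7'(=O)–ring C enone at ring B is the retron of an alkyne–carbonyl metathesis. C2≡C7' is read as an aryl alkyne, and the ketone O as the O of a formyl group (C1) on C8a of ring A.
Retrosynthetic cuts, in order: three O–Si bonds; C1=C2 (ring B opens to an isomeric acyclic alkynyl benzaldehyde); C1–C8a (ArBr to ArCHO); C7'–ring C (Sonogashira); C2≡C7' (aldehyde homologation); C3–C9 (enolate hydroxymethylation); C8a–Br.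
Forward: dihydroferulic acid is silylated, brominated at C8a, loaded on the auxiliary, hydroxymethylated at C3 and taken through the Weinreb amide to the terminal alkyne. This is joined to ring C and formylated; only then is ring B, the only ring made, closed, and global desilylation ends the route.
Stereochemistry: the single stereocentre C3 is set by the (R)-4-benzyloxazolidinone-controlled titanium enolate hydroxymethylation and is only carried along afterwards. The change of descriptor from S to R at the alkyne stage is a CIP priority effect, not an inversion.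

Key step: step 11

Assumption: the three starting materials and all named reagents are taken as commercially available; TIPS = triisopropylsilyl.

Step 1
Reactants: 1 3-(4-hydroxy-3-methoxyphenyl)propanoic acid (dihydroferulic acid)
Product: 3 3-[3-methoxy-4-(triisopropylsilyloxy)phenyl]propanoic acid, via bis-TIPS silyl ester 2 (not isolated)
Conditions: TIPSCl (2.3 equiv), imidazole, DMF, rt; then K2CO3, THF/MeOH/H2O, rt; acidify to pH 4
Reagents that add atoms: triisopropylsilyl chloride, CC(C)[Si](Cl)(C(C)C)C(C)C
Why: Exhaustive silylation (silyl ether protection) followed by mild carbonate hydrolysis should leave only the phenol capped, because a silyl ester is cleaved far faster than a hindered aryl TIPS ether.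

Step 2
Reactants: 3 3-[3-methoxy-4-(triisopropylsilyloxy)phenyl]propanoic acid
Product: 4 3-[2-bromo-5-methoxy-4-(triisopropylsilyloxy)phenyl]propanoic acid
Conditions: NBS, MeCN, 0 °C → rt, dark
Reagents that add atoms: N-bromosuccinimide, O=C1CCC(=O)N1Br
Why: Electrophilic aromatic bromination with NBS in a polar solvent should enter para to the methoxy group and ortho to the side chain (future C8a), as this site is activated by both groups whereas the position next to the bulky OTIPS group and the position between OMe and the chain are hindered.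

Step 3
Reactants: 4 3-[2-bromo-5-methoxy-4-(triisopropylsilyloxy)phenyl]propanoic acid; 5 (R)-4-benzyl-1,3-oxazolidin-2-one
Product: 7 (4R)-4-benzyl-3-{3-[2-bromo-5-methoxy-4-(triisopropylsilyloxy)phenyl]propanoyl}-1,3-oxazolidin-2-one, via mixed pivalic anhydride 6 (not isolated)
Conditions: PivCl, Et3N, THF, −20 °C; then LiCl, 5, −20 °C → rt
Reagents that add atoms: pivaloyl chloride, CC(C)(C)C(=O)Cl (its atoms are held only in 6)
Why: N-acylation of the oxazolidinone through the mixed pivalic anhydride with LiCl/Et3N is a standard way to load the auxiliary, the nucleophile attacking the less hindered acyl carbon of 6.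

Step 4
Reactants: 7 (4R)-4-benzyl-3-{3-[2-bromo-5-methoxy-4-(triisopropylsilyloxy)phenyl]propanoyl}-1,3-oxazolidin-2-one
Product: 9 (4R)-4-benzyl-3-{(2S)-2-[2-bromo-5-methoxy-4-(triisopropylsilyloxy)benzyl]-3-hydroxypropanoyl}-1,3-oxazolidin-2-one, via chlorotitanium Z-enolate 8 (not isolated)
Conditions: TiCl4, iPr2NEt, CH2Cl2, 0 °C; then 1,3,5-trioxane, TiCl4, 0 °C; aq. NH4Cl
Reagents that add atoms: 1,3,5-trioxane, C1OCOCO1 (one CH2O unit); titanium tetrachloride, Cl[Ti](Cl)(Cl)Cl (its atoms are held only in 8)
Why: This is the auxiliary-controlled alkylation (Evans-type hydroxymethylation) of a chelated chlorotitanium Z-enolate with TiCl4-activated trioxane as formaldehyde source, in which the benzyl group of the (R)-auxiliary shields one enolate face so that the CH2OH carbon (C9) enters from the other face and sets the S centre that becomes C3.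

Step 5
Reactants: 9 (4R)-4-benzyl-3-{(2S)-2-[2-bromo-5-methoxy-4-(triisopropylsilyloxy)benzyl]-3-hydroxypropanoyl}-1,3-oxazolidin-2-one
Product: 10 (2S)-2-[2-bromo-5-methoxy-4-(triisopropylsilyloxy)benzyl]-3-hydroxy-N-methoxy-N-methylpropanamide
Conditions: MeNH(OMe)·HCl, AlMe3, CH2Cl2, −20 → 0 °C; aq. potassium sodium tartrate
Reagents that add atoms: N,O-dimethylhydroxylamine hydrochloride, CNOC.Cl
Why: Aluminium amide transamination of a beta-hydroxy imide (Weinreb amide formation) should be directed to the exocyclic carbonyl by the aluminium alkoxide formed at the free C9 hydroxyl, frees the auxiliary for recovery and does not enolise the alpha centre.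

Step 6
Reactants: 10 (2S)-2-[2-bromo-5-methoxy-4-(triisopropylsilyloxy)benzyl]-3-hydroxy-N-methoxy-N-methylpropanamide
Product: 11 (2S)-2-[2-bromo-5-methoxy-4-(triisopropylsilyloxy)benzyl]-N-methoxy-N-methyl-3-(triisopropylsilyloxy)propanamide
Conditions: TIPSCl, imidazole, DMAP (cat.), DMF, rt
Reagents that add atoms: triisopropylsilyl chloride, CC(C)[Si](Cl)(C(C)C)C(C)C
Why: Standard silyl ether protection of an unhindered primary alcohol, chosen so that all three hydroxyl groups carry the same acid-tolerant, fluoride-labile group.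

Step 7
Reactants: 11 (2S)-2-[2-bromo-5-methoxy-4-(triisopropylsilyloxy)benzyl]-N-methoxy-N-methyl-3-(triisopropylsilyloxy)propanamide
Product: 13 (3R)-4-[2-bromo-5-methoxy-4-(triisopropylsilyloxy)phenyl]-3-[(triisopropylsilyloxy)methyl]but-1-yne, via alpha-branched aldehyde 12 (not isolated)
Conditions: iBu2AlH, CH2Cl2, −78 °C; then MeOH, K2CO3, dimethyl (1-diazo-2-oxopropyl)phosphonate, −78 °C → rt
Reagents that add atoms: dimethyl (1-diazo-2-oxopropyl)phosphonate, COP(=O)(OC)C(=[N+]=[N-])C(C)=O
Why: Partial reduction of the Weinreb amide stops at the chelated tetrahedral adduct, which releases aldehyde 12 on addition of methanol, and Ohira–Bestmann homologation (Seyferth–Gilbert type) in the same flask converts the formyl group into the terminal alkyne quickly enough that the alpha centre, unchanged in space and now called R by the priority rules, should not epimerise.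

Step 8
Reactants: 14 4-iodo-2-methoxyphenol
Product: 15 (4-iodo-2-methoxyphenoxy)triisopropylsilane
Conditions: TIPSCl, imidazole, DMF, rt
Reagents that add atoms: triisopropylsilyl chloride, CC(C)[Si](Cl)(C(C)C)C(C)C
Why: Standard silyl ether protection of a phenol, which keeps the ring C oxygen a para donor while removing its acidic proton before the organolithium and Lewis acid steps.

Step 9
Reactants: 13 (3R)-4-[2-bromo-5-methoxy-4-(triisopropylsilyloxy)phenyl]-3-[(triisopropylsilyloxy)methyl]but-1-yne; 15 (4-iodo-2-methoxyphenoxy)triisopropylsilane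
Product: 16 (3R)-4-[2-bromo-5-methoxy-4-(triisopropylsilyloxy)phenyl]-1-[3-methoxy-4-(triisopropylsilyloxy)phenyl]-3-[(triisopropylsilyloxy)methyl]but-1-yne
Conditions: PdCl2(PPh3)2 (3 mol %), CuI (6 mol %), Et3N/THF, rt
Reagents that add atoms: none
Why: Sonogashira coupling, in which zerovalent palladium inserts into the C–I bond of 15 at room temperature far faster than into the electron-rich, ortho-substituted C–Br bond of 13, so that the bromide survives for the next step.

Step 10
Reactants: 16 (3R)-4-[2-bromo-5-methoxy-4-(triisopropylsilyloxy)phenyl]-1-[3-methoxy-4-(triisopropylsilyloxy)phenyl]-3-[(triisopropylsilyloxy)methyl]but-1-yne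
Product: 18 4-methoxy-2-{(2R)-4-[3-methoxy-4-(triisopropylsilyloxy)phenyl]-2-[(triisopropylsilyloxy)methyl]but-3-yn-1-yl}-5-(triisopropylsilyloxy)benzaldehyde, via aryllithium 17 (not isolated)
Conditions: n-BuLi (1.05 equiv), THF, −78 °C, 10 min; DMF, −78 → 0 °C; H2O
Reagents that add atoms: N,N-dimethylformamide, CN(C)C=O; n-butyllithium, [Li]CCCC (its lithium is held only in 17)
Why: Bromine–lithium exchange followed by formylation with DMF (Bouveault-type aldehyde synthesis) is faster at −78 °C than propargylic deprotonation or 5-exo-dig carbolithiation of the electron-rich internal alkyne, and the silyl ethers are inert to the short exposure.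

Step 11
Reactants: 18 4-methoxy-2-{(2R)-4-[3-methoxy-4-(triisopropylsilyloxy)phenyl]-2-[(triisopropylsilyloxy)methyl]but-3-yn-1-yl}-5-(triisopropylsilyloxy)benzaldehyde
Product: 20 [(3R)-6-methoxy-7-(triisopropylsilyloxy)-3-[(triisopropylsilyloxy)methyl]-3,4-dihydronaphthalen-2-yl][3-methoxy-4-(triisopropylsilyloxy)phenyl]methanone, via ring-fused oxetene 19 (not isolated)
Conditions: FeCl3 (10 mol %), 4 Å MS, ClCH2CH2Cl, rt → 60 °C
Reagents that add atoms: none
Why: FeCl3 binds the formyl oxygen on ring A, the alkyne carbon next to C3 (future C2) attacks the formyl carbon (future C1), the resulting vinyl cation sits on the carbon bearing ring C, the iron alkoxide oxygen collapses on it to give oxetene 19 (formal [2+2]), and a four-electron electrocyclic opening of 19 delivers the C1=C2 bond and the aroyl C=O, so that the aldehyde oxygen ends up as the ketone oxygen in a waste-free isomerisation. The closest known reaction type is the Lewis acid catalysed intramolecular alkyne–carbonyl metathesis of aryl alkynes tethered by three atoms to a benzaldehyde, which gives 3-acyl-2H-chromenes, 3-acyl-1,2-dihydroquinolines and carbocyclic enones. Ring B closes in the 6-exo-trig mode at the formyl carbon with the alkyne reacting exo (6-exo-dig), and the four-membered oxetene is a temporary ring that closes by O-capture of the vinyl cation and is opened again in the same flask. No stereocentre is created in 20: C1 of 19 is transient and both of its epimers open to the same enone, while C3 keeps its R configuration because its C–H bond is neither ionised nor enolised on this path. The step needs regioselectivity (C1 to the alkyl-side alkyne carbon, not the 7-endo alternative), which the para-silyloxy donor of ring C secures by localising the positive charge on the aryl-side carbon and which the three-atom tether reinforces, and chemoselectivity, which the bulky TIPS caps secure by keeping the C9 oxygen from adding to the alkyne or the aldehyde. Traces of water are harmless, since Markovnikov hydration followed by aldol condensation leads to the same product 20.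

Step 12
Reactants: 20 [(3R)-6-methoxy-7-(triisopropylsilyloxy)-3-[(triisopropylsilyloxy)methyl]-3,4-dihydronaphthalen-2-yl][3-methoxy-4-(triisopropylsilyloxy)phenyl]methanone
Product: 21 [(3R)-7-hydroxy-3-(hydroxymethyl)-6-methoxy-3,4-dihydronaphthalen-2-yl](4-hydroxy-3-methoxyphenyl)methanone (target)
Conditions: Bu4NF (3.6 equiv), AcOH (3.6 equiv), THF, 0 °C → rt, Ar
Reagents that add atoms: none
Why: Fluoride-driven cleavage of all three Si–O bonds in one operation (global desilylation), buffered with acetic acid so that no free phenoxide is present that could promote oxidation, aromatisation or conjugate addition at the enone, and C3 is not touched.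

Compound list
1 | 3-(4-hydroxy-3-methoxyphenyl)propanoic acid | COc1cc(CCC(=O)O)ccc1O | starting material
2 | triisopropylsilyl 3-[3-methoxy-4-(triisopropylsilyloxy)phenyl]propanoate | COc1cc(CCC(=O)O[Si](C(C)C)(C(C)C)C(C)C)ccc1O[Si](C(C)C)(C(C)C)C(C)C | intermediate
3 | 3-[3-methoxy-4-(triisopropylsilyloxy)phenyl]propanoic acid | COc1cc(CCC(=O)O)ccc1O[Si](C(C)C)(C(C)C)C(C)C | intermediate
4 | 3-[2-bromo-5-methoxy-4-(triisopropylsilyloxy)phenyl]propanoic acid | COc1cc(CCC(=O)O)c(Br)cc1O[Si](C(C)C)(C(C)C)C(C)C | intermediate
5 | (R)-4-benzyl-1,3-oxazolidin-2-one | O=C1N[C@H](Cc2ccccc2)CO1 | starting material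
6 | mixed anhydride of 4 with pivalic acid | COc1cc(CCC(=O)OC(=O)C(C)(C)C)c(Br)cc1O[Si](C(C)C)(C(C)C)C(C)C | intermediate
7 | (4R)-4-benzyl-3-{3-[2-bromo-5-methoxy-4-(triisopropylsilyloxy)phenyl]propanoyl}-1,3-oxazolidin-2-one | COc1cc(CCC(=O)N2[C@H](Cc3ccccc3)COC2=O)c(Br)cc1O[Si](C(C)C)(C(C)C)C(C)C | intermediate
8 | trichlorotitanium (Z)-enolate of 7 | COc1cc(C/C=C(\O[Ti](Cl)(Cl)Cl)N2[C@H](Cc3ccccc3)COC2=O)c(Br)cc1O[Si](C(C)C)(C(C)C)C(C)C | intermediate
9 | (4R)-4-benzyl-3-{(2S)-2-[2-bromo-5-methoxy-4-(triisopropylsilyloxy)benzyl]-3-hydroxypropanoyl}-1,3-oxazolidin-2-one | COc1cc(C[C@H](C(=O)N2[C@H](Cc3ccccc3)COC2=O)CO)c(Br)cc1O[Si](C(C)C)(C(C)C)C(C)C | intermediate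
10 | (2S)-2-[2-bromo-5-methoxy-4-(triisopropylsilyloxy)benzyl]-3-hydroxy-N-methoxy-N-methylpropanamide | COc1cc(C[C@H](C(=O)N(C)OC)CO)c(Br)cc1O[Si](C(C)C)(C(C)C)C(C)C | intermediate
11 | (2S)-2-[2-bromo-5-methoxy-4-(triisopropylsilyloxy)benzyl]-N-methoxy-N-methyl-3-(triisopropylsilyloxy)propanamide | COc1cc(C[C@H](C(=O)N(C)OC)CO[Si](C(C)C)(C(C)C)C(C)C)c(Br)cc1O[Si](C(C)C)(C(C)C)C(C)C | intermediate
12 | (2S)-2-[2-bromo-5-methoxy-4-(triisopropylsilyloxy)benzyl]-3-(triisopropylsilyloxy)propanal | COc1cc(C[C@H](C=O)CO[Si](C(C)C)(C(C)C)C(C)C)c(Br)cc1O[Si](C(C)C)(C(C)C)C(C)C | intermediate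
13 | (3R)-4-[2-bromo-5-methoxy-4-(triisopropylsilyloxy)phenyl]-3-[(triisopropylsilyloxy)methyl]but-1-yne | COc1cc(C[C@H](C#C)CO[Si](C(C)C)(C(C)C)C(C)C)c(Br)cc1O[Si](C(C)C)(C(C)C)C(C)C | intermediate
14 | 4-iodo-2-methoxyphenol | COc1cc(I)ccc1O | starting material
15 | (4-iodo-2-methoxyphenoxy)triisopropylsilane | COc1cc(I)ccc1O[Si](C(C)C)(C(C)C)C(C)C | intermediate
16 | (3R)-4-[2-bromo-5-methoxy-4-(triisopropylsilyloxy)phenyl]-1-[3-methoxy-4-(triisopropylsilyloxy)phenyl]-3-[(triisopropylsilyloxy)methyl]but-1-yne | COc1cc(C[C@H](C#Cc2ccc(O[Si](C(C)C)(C(C)C)C(C)C)c(OC)c2)CO[Si](C(C)C)(C(C)C)C(C)C)c(Br)cc1O[Si](C(C)C)(C(C)C)C(C)C | intermediate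
17 | aryllithium from 16 (Li in place of Br) | COc1cc(C[C@H](C#Cc2ccc(O[Si](C(C)C)(C(C)C)C(C)C)c(OC)c2)CO[Si](C(C)C)(C(C)C)C(C)C)c([Li])cc1O[Si](C(C)C)(C(C)C)C(C)C | intermediate
18 | 4-methoxy-2-{(2R)-4-[3-methoxy-4-(triisopropylsilyloxy)phenyl]-2-[(triisopropylsilyloxy)methyl]but-3-yn-1-yl}-5-(triisopropylsilyloxy)benzaldehyde | COc1cc(C[C@H](C#Cc2ccc(O[Si](C(C)C)(C(C)C)C(C)C)c(OC)c2)CO[Si](C(C)C)(C(C)C)C(C)C)c(C=O)cc1O[Si](C(C)C)(C(C)C)C(C)C | intermediate
19 | oxetene fused across C1–C2 of ring B (O on C1, C2=C7' inside the four-membered ring, ring C on C7'; 3R, transient C1 configuration left open) | COc1cc2c(cc1O[Si](C(C)C)(C(C)C)C(C)C)C1OC(c3ccc(O[Si](C(C)C)(C(C)C)C(C)C)c(OC)c3)=C1[C@H](CO[Si](C(C)C)(C(C)C)C(C)C)C2 | intermediate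
20 | [(3R)-6-methoxy-7-(triisopropylsilyloxy)-3-[(triisopropylsilyloxy)methyl]-3,4-dihydronaphthalen-2-yl][3-methoxy-4-(triisopropylsilyloxy)phenyl]methanone | COc1cc(C(=O)C2=Cc3cc(O[Si](C(C)C)(C(C)C)C(C)C)c(OC)cc3C[C@H]2CO[Si](C(C)C)(C(C)C)C(C)C)ccc1O[Si](C(C)C)(C(C)C)C(C)C | intermediate
21 | [(3R)-7-hydroxy-3-(hydroxymethyl)-6-methoxy-3,4-dihydronaphthalen-2-yl](4-hydroxy-3-methoxyphenyl)methanone | COc1cc(C(=O)C2=Cc3cc(O)c(OC)cc3C[C@H]2CO)ccc1O | target

Total step count: 12. Longest linear sequence: 11 steps (steps 1–7 and 9–12, from 1 to 21).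

Steps most likely to fail

1. Step 11.
- What may go wrong: the Lewis acid may strip a silyl ether before cyclisation, so that the C9 oxygen adds to the activated alkyne.
- The donor-deactivated formyl group may also react too slowly, or a 1,5-hydride shift from C3–H to the activated formyl carbon may erode the stereocentre.
- Fallback: it sets out from 18 and comes back at 20, and makes the same bond in two known operations. The alkyne of 18 would first be hydrated in the Markovnikov sense with (Ph3P)AuNTf2 (cat.) in wet 1,4-dioxane. The donor-substituted ring C directs water to the aryl-side carbon. This gives the keto aldehyde 4-methoxy-2-{(2R)-4-[3-methoxy-4-(triisopropylsilyloxy)phenyl]-4-oxo-2-[(triisopropylsilyloxy)methyl]butyl}-5-(triisopropylsilyloxy)benzaldehyde F1.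
- F1 has a single enolisable position (C2). It would be closed by an intramolecular aldol condensation (piperidine/AcOH, toluene, reflux with removal of water, 6-enolexo-exo-trig) to give 20.

2. Step 10.
- What may go wrong: the aryllithium may add across the tethered alkyne (5-exo-dig carbolithiation). It may also be quenched by the propargylic C3–H, which would erode the stereocentre, before DMF traps it.
- Fallback: it sets out from 13 and comes back at 18, and reverses the order of coupling and formylation. Compound 13 would be treated with n-BuLi (2.1 equiv, THF, −78 °C) to give the C,C-dilithiated alkyne (lithium acetylide plus aryllithium) F2. In F2 the alkyne is masked as its anion, so it can neither be carbolithiated nor lose its propargylic proton.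
- One equivalent of DMF at −78 °C should be taken up by the far more reactive aryllithium. A cold aqueous quench would then give 4-methoxy-2-{(2R)-2-[(triisopropylsilyloxy)methyl]but-3-yn-1-yl}-5-(triisopropylsilyloxy)benzaldehyde F3.
- Sonogashira coupling of F3 with 15 (PdCl2(PPh3)2, CuI, Et3N/THF, rt), which tolerates the aldehyde, gives 18.

3. Step 7.
- What may go wrong: epimerisation of the alpha centre of the aldehyde, beta-elimination of silyloxide, or loss of the phenolic silyl group in basic methanol.
- Fallback: it sets out from 11 and comes back at 13, and takes the aldehyde out of the protic basic medium altogether. Compound 11 would be reduced with iBu2AlH at −78 °C, and aldehyde 12 isolated after a cold potassium sodium tartrate work-up.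
- Aldehyde 12 would then be added at −78 °C to preformed lithiated trimethylsilyldiazomethane (TMSCHN2, n-BuLi, THF). The Colvin rearrangement of the derived alkylidene carbene gives 13 under aprotic, non-equilibrating conditions. No free butyllithium is present that could touch the aryl bromide.
- This fallback makes no compound outside the list (F0).

Further compounds
F1 | step 11 | 4-methoxy-2-{(2R)-4-[3-methoxy-4-(triisopropylsilyloxy)phenyl]-4-oxo-2-[(triisopropylsilyloxy)methyl]butyl}-5-(triisopropylsilyloxy)benzaldehyde | COc1cc(C[C@H](CC(=O)c2ccc(O[Si](C(C)C)(C(C)C)C(C)C)c(OC)c2)CO[Si](C(C)C)(C(C)C)C(C)C)c(C=O)cc1O[Si](C(C)C)(C(C)C)C(C)C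
F2 | step 10 | C,C-dilithiated alkyne from 13 (lithium acetylide plus aryllithium) | COc1cc(C[C@H](C#C[Li])CO[Si](C(C)C)(C(C)C)C(C)C)c([Li])cc1O[Si](C(C)C)(C(C)C)C(C)C
F3 | step 10 | 4-methoxy-2-{(2R)-2-[(triisopropylsilyloxy)methyl]but-3-yn-1-yl}-5-(triisopropylsilyloxy)benzaldehyde | COc1cc(C[C@H](C#C)CO[Si](C(C)C)(C(C)C)C(C)C)c(C=O)cc1O[Si](C(C)C)(C(C)C)C(C)C
F0 | step 7 | none | none
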